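**Plan**

- Retrosynthesis: the butenolide is cut at C12–C13 (Stille coupling of a stannane grown from a C9 ethynyl group). The 6-acetate and 7,8-diol are traced to a C6 ketone with a C8 exocyclic methylene, and ring B is cut at C6–C7. Then C9–C20 (lactone methylation), C9–C10 (Ireland–Claisen) and C5–C19 (Birch methylation) are cut.
- Enabling feature: C6 is a carbinol carbon next to quaternary C5, and the C7 oxygen and the C8 methyl can both grow from a C8 methylene. Ring B (C5–C10) is therefore a disguised 3-methylenecyclohexanol, reachable from a C6 aldehyde on C5 and an isopropenyl group on C9.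
- Forward: ring A comes from 2-methylbenzoic acid by Birch reductive methylation. The C9 unit is attached at C10 by Ireland–Claisen rearrangement and tied back to C6 as a temporary δ-lactone. Lactone methylation, diene reduction and lactol alkynylation give the aldehyde, ring B closes by the carbonyl-ene reaction, and the oxygen pattern and side chain follow.
- Stereochemistry: C5 from the prolinol-ether auxiliary; C10 by suprafacial transfer from C2; C9 by alkylation anti to the C19 methyl; C6 axial from the ene chair, then reset by Luche reduction; C7/C8 by OsO4 anti to the acetate and the axial methyls; the E alkene by syn hydrostannation.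

Key step: step 14

Remark: clerodane numbering is used throughout (ring A = C1–C5, C10; ring B = C5–C10; C17 on C8, C18 on C4, C19 on C5, C20 on C9, side chain C11/C12); α is the face of the C19 methyl, β the face of H-10.

Assumption: the (R)-auxiliary is taken to steer the Birch methylation to the (R)-configured quaternary carbon, as in the accepted model for 2-alkylbenzamides; were the sense opposite, the enantiomeric auxiliary would be used.

**Step 1**
Reactants: 1 2-methylbenzoic acid; 2 (R)-2-(methoxymethyl)pyrrolidine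
Product: 4 [(2R)-2-(methoxymethyl)pyrrolidin-1-yl](2-methylphenyl)methanone, via 2-methylbenzoyl chloride 3 (not isolated)
Conditions: SOCl2, cat. DMF, toluene, 70 °C; then 2, Et3N, CH2Cl2, 0 °C to rt
Reagents that add atoms: none
Why: N-acylation of the secondary amine by the acid chloride is dependable for ortho-substituted benzoic acids.

**Step 2**
Reactants: 4 the benzamide
Product: 6 [(1R)-1,2-dimethylcyclohexa-2,5-dien-1-yl][(2R)-2-(methoxymethyl)pyrrolidin-1-yl]methanone, via potassium enolate 5 (not isolated)
Conditions: K, NH3(l), THF, t-BuOH (1 equiv), −78 °C; then MeI, −78 °C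
Reagents that add atoms: iodomethane, CI
Why: Birch reduction gives the amide enolate of the 1,4-dihydroarene, which should be methylated on one face under control of the prolinol ether auxiliary (asymmetric Birch reduction–alkylation), setting C5.

**Step 3**
Reactants: 6 the diene amide
Product: 7 [(1R)-1,2-dimethylcyclohexa-2,5-dien-1-yl]methanol
Conditions: LiNH2BH3, THF, 0 °C to rt
Reagents that add atoms: none
Why: lithium amidotrihydroborate reduces hindered tertiary amides to primary alcohols with C–N cleavage, releasing the auxiliary and leaving the skipped diene alone.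

**Step 4**
Reactants: 7 the dienyl methanol
Product: 8 tert-butyl{[(1R)-1,2-dimethylcyclohexa-2,5-dien-1-yl]methoxy}diphenylsilane
Conditions: t-BuPh2SiCl, imidazole, DMF, rt
Reagents that add atoms: tert-butyl(chloro)diphenylsilane, CC(C)(C)[Si](Cl)(c1ccccc1)c1ccccc1
Why: routine silylation of the neopentyl primary alcohol; the bulky silyloxymethyl group later differentiates the two faces of ring A.

**Step 5**
Reactants: 8 the silyl ether
Product: 9 (4R)-4-{[tert-butyl(diphenyl)silyl]oxymethyl}-3,4-dimethylcyclohexa-2,5-dien-1-one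
Conditions: CrO3, 3,5-dimethylpyrazole, CH2Cl2, −20 °C
Reagents that add atoms: chromium trioxide, O=[Cr](=O)=O
Why: allylic oxidation at the doubly allylic C2 methylene gives the cross-conjugated dienone, a known outcome for 3,3-disubstituted cyclohexa-1,4-dienes.

**Step 6**
Reactants: 9 the dienone
Product: 10 (1S,4R)-4-{[tert-butyl(diphenyl)silyl]oxymethyl}-3,4-dimethylcyclohexa-2,5-dien-1-ol (hydroxyl cis to the silyloxymethyl group)
Conditions: NaBH4, CeCl3·7H2O, MeOH, −78 °C
Reagents that add atoms: none
Why: Luche 1,2-reduction; hydride should add anti to the larger and more electronegative silyloxymethyl substituent on C5, placing the C2 hydroxyl cis to it.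

**Step 7**
Reactants: 10 the cis-dienol; 11 3-methylbut-2-enoic acid
Product: 12 (1R,4R)-4-{[tert-butyl(diphenyl)silyl]oxymethyl}-3,4-dimethylcyclohexa-2,5-dien-1-yl 3-methylbut-2-enoate (acyloxy group cis to the C19 methyl)
Conditions: PPh3, DIAD, toluene, −20 to 0 °C
Reagents that add atoms: none
Why: Mitsunobu esterification inverts C2 by SN2 displacement (no hydrogen on a neighbouring sp3 carbon, so no elimination), which puts the ester oxygen on the methyl face as the rearrangement requires.

**Step 8**
Reactants: 12 the dienyl ester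
Product: 15 2-[6-({[tert-butyl(diphenyl)silyl]oxy}methyl)-5,6-dimethylcyclohexa-2,4-dien-1-yl]-3-methylbut-3-enoic acid as a mixture of C9 epimers, via silyl ketene acetal 13 (not isolated), via trimethylsilyl ester 14 (not isolated)
Conditions: LiN(i-Pr)2, Me3SiCl, THF/DMPU, −78 to 50 °C; then aq. NH4Cl
Reagents that add atoms: none
Why: Ireland–Claisen rearrangement: γ-deprotonation gives the silyl dienyl ketene acetal, and the suprafacial [3,3] shift through the unsubstituted allyl terminus transfers the C2–O configuration to C10, forming C9–C10 cis to the C19 methyl; C9 is left uncontrolled on purpose.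

**Step 9**
Reactants: 15 the silyloxy acid
Product: 17 8,8a-dimethyl-4-(prop-1-en-2-yl)-1,4,4a,8a-tetrahydro-3H-isochromen-3-one (trans-fused; both C9 epimers), via hydroxy acid 16 (not isolated)
Conditions: Bu4NF, THF, rt; then EDC·HCl, DMAP, CH2Cl2, rt
Reagents that add atoms: none
Why: fluoride desilylation then carbodiimide lactonisation gives the trans-fused δ-lactone, which ties C11 to the C6 oxygen and places C9 in a rigid ring.

**Step 10**
Reactants: 17 the lactone
Product: 19 4,8,8a-trimethyl-4-(prop-1-en-2-yl)-1,4,4a,8a-tetrahydro-3H-isochromen-3-one (C20 methyl on the face opposite to the C19 methyl), via lithium enolate 18 (not isolated)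
Conditions: LiN(i-Pr)2, THF, −78 °C; then MeI, DMPU, −78 to −20 °C
Reagents that add atoms: iodomethane, CI
Why: α-alkylation of the lactone dienolate; both C9 epimers converge on one enolate, and iodomethane should enter anti to the syn-axial C19 methyl, as in alkylations of trans-fused enolates bearing a 1,3-related angular methyl, which gives the C9 configuration of the target.

**Step 11**
Reactants: 19 the diene lactone
Product: 20 4,8,8a-trimethyl-4-(prop-1-en-2-yl)-1,4,4a,5,6,8a-hexahydro-3H-isochromen-3-one
Conditions: TsNHNH2, NaOAc, THF/H2O, reflux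
Reagents that add atoms: none
Why: diimide reduction is fastest at the disubstituted end of a conjugated cyclohexadiene and slow for trisubstituted and hindered 1,1-disubstituted alkenes, so only C1=C2 should be saturated.

**Step 12**
Reactants: 20 the lactone
Product: 22 [6-(3,4-dimethylpent-4-en-1-yn-3-yl)-1,2-dimethylcyclohex-2-en-1-yl]methanol (CH2OH and the C9 substituent trans on ring A), via lactol 21 (not isolated)
Conditions: i-Bu2AlH, CH2Cl2, −78 °C; then MeOH, K2CO3, dimethyl (1-diazo-2-oxopropyl)phosphonate, rt
Reagents that add atoms: dimethyl (1-diazo-2-oxopropyl)phosphonate, CC(=O)C(=[N+]=[N-])P(=O)(OC)OC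
Why: the hindered lactone should stop at the lactol, and Seyferth–Gilbert homologation of its open hydroxy aldehyde form turns C11 into an ethynyl group while freeing the C6 alcohol.

**Step 13**
Reactants: 22 the alkynol
Product: 23 6-(3,4-dimethylpent-4-en-1-yn-3-yl)-1,2-dimethylcyclohex-2-ene-1-carbaldehyde
Conditions: Dess–Martin periodinane, CH2Cl2, rt
Reagents that add atoms: none
Why: Dess–Martin oxidation of the neopentyl alcohol gives the non-enolisable aldehyde without touching alkene or alkyne.

**Step 14**
Reactants: 23 the aldehyde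
Product: 24 4-ethynyl-4,8,8a-trimethyl-3-methylidene-1,2,3,4,4a,5,6,8a-octahydronaphthalen-1-ol (trans-decalin; 6β axial hydroxyl, 9α methyl, 9β ethynyl)
Conditions: Me2AlCl, CH2Cl2, −78 to 0 °C
Reagents that add atoms: none
Why: Me2AlCl coordinates the C6 aldehyde; the terminal carbon C7 of the C9 isopropenyl group then bonds to C6 while a C17 hydrogen passes to the carbonyl oxygen through a six-membered array, concerted or by way of a short-lived tertiary cation at C8, leaving the C8=C17 exocyclic alkene. The closest known reaction type is the Me2AlCl-promoted type 2 intramolecular carbonyl-ene cyclisation of aldehydes carrying a 1,1-disubstituted alkene to 3-methylenecyclohexanols. Ring B closes as a six-membered chair in the type 2 mode (the central ene carbon C8 carries the tether, with exo attack on the carbonyl), and the trans ring fusion follows from the trans disposition of C6 and C9 on ring A fixed in steps 2 and 8. The new stereocentre C6 is controlled by the chair transition state, in which the oxygen must sit axial (β) to reach the C17 hydrogen. The step needs chemoselectivity among three π systems and ene closure over chloride trapping: only the isopropenyl group has both a terminus within reach of C6 and an allylic hydrogen (C3=C4 could only close a three- or four-membered ring, the ethynyl group has no allylic hydrogen), and the methyl–aluminium bonds scavenge HCl. The aldehyde is neopentylic and cannot enolise, so no aldol or epimerisation pathway competes.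

**Step 15**
Reactants: 24 the homoallylic alcohol
Product: 26 4-ethynyl-3,4,8,8a-tetramethyl-4a,5,6,8a-tetrahydronaphthalen-1(4H)-one (C6 ketone conjugated with C7=C8), via deconjugated enone 25 (not isolated)
Conditions: Dess–Martin periodinane, CH2Cl2, rt; then DBU, rt
Reagents that add atoms: none
Why: alcohol oxidation followed by base-mediated migration of the exocyclic double bond into conjugation; C7 is the only enolisable position.

**Step 16**
Reactants: 26 the enone
Product: 27 the 3β,4β-epoxide of 26
Conditions: mCPBA, CH2Cl2, 0 °C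
Reagents that add atoms: 3-chloroperoxybenzoic acid, OOC(=O)c1cccc(Cl)c1
Why: Prilezhaev epoxidation selects the electron-rich C3=C4 alkene over the enone and the alkyne and attacks anti to the C19 methyl; the epoxide masks C3=C4, which would otherwise compete in the dihydroxylation.

**Step 17**
Reactants: 27 the epoxy enone
Product: 28 the 6α-allylic alcohol (equatorial hydroxyl)
Conditions: NaBH4, CeCl3·7H2O, MeOH, −78 to 0 °C
Reagents that add atoms: none
Why: Luche reduction; axial hydride delivery from the β face, anti to the axial C19 methyl on C5, should give the equatorial 6α-alcohol.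

**Step 18**
Reactants: 28 the allylic alcohol
Product: 29 the 6α-acetate
Conditions: Ac2O, Et3N, cat. DMAP, CH2Cl2, rt
Reagents that add atoms: acetic anhydride, CC(=O)OC(C)=O
Why: DMAP-catalysed acetylation fixes the C6 acetate before the C7 and C8 hydroxyls exist, which settles the differentiation of the three oxygens.

**Step 19**
Reactants: 29 the allylic acetate
Product: 30 the 6α-acetoxy-7β,8β-diol (3β,4β-epoxide and C9 ethynyl retained)
Conditions: OsO4 (cat.), N-methylmorpholine N-oxide, acetone/H2O, rt
Reagents that add atoms: N-methylmorpholine N-oxide, C[N+]1([O-])CCOCC1; water, O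
Why: catalytic OsO4 syn-dihydroxylation of the only remaining alkene, approached anti to the allylic acetate and to the axial C19 and C20 methyls; the alkyne is far less reactive.

**Step 20**
Reactants: 30 the epoxy diol acetate
Product: 31 the 6α-acetoxy-7β,8β-dihydroxy-9-ethynyl decalin with C3=C4 restored
Conditions: Zn, NaI, NaOAc, AcOH, rt
Reagents that add atoms: none
Why: epoxide deoxygenation by iodohydrin formation and zinc-induced reductive elimination, the classical way of unmasking a trisubstituted alkene next to a quaternary carbon (steroid 5,6-epoxide to 5-ene).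

**Step 21**
Reactants: 31 the alkyne
Product: 32 the (E)-2-(tributylstannyl)vinyl compound at C9
Conditions: Bu3SnH, PdCl2(PPh3)2 (cat.), THF, 0 °C to rt
Reagents that add atoms: tributyltin hydride, CCCC[SnH](CCCC)CCCC
Why: palladium-catalysed syn hydrostannation of the terminal alkyne; the quaternary propargylic carbon should direct tin to the terminal carbon and give the E-vinylstannane.

**Step 22**
Reactants: 32 the vinylstannane; 33 4-bromofuran-2(5H)-one
Product: 34 CNP0279118.1 (6α-acetoxy-7β,8β-dihydroxy clerodane with the (E)-C11=C12 butenolide side chain)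
Conditions: Pd2(dba)3 (dba = dibenzylideneacetone), AsPh3, CuI, NMP, rt to 40 °C
Reagents that add atoms: none
Why: Stille coupling proceeds with retention of alkene geometry under neutral conditions that should leave the acetate and the free diol untouched.

**Compound list**

1 | 2-methylbenzoic acid | Cc1ccccc1C(=O)O | starting material
2 | (R)-2-(methoxymethyl)pyrrolidine | COC[C@H]1CCCN1 | starting material
3 | 2-methylbenzoyl chloride | Cc1ccccc1C(Cl)=O | intermediate
4 | [(2R)-2-(methoxymethyl)pyrrolidin-1-yl](2-methylphenyl)methanone | COC[C@H]1CCCN1C(=O)c1ccccc1C | intermediate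
5 | potassium [(2R)-2-(methoxymethyl)pyrrolidin-1-yl](2-methylcyclohexa-2,5-dien-1-ylidene)methanolate (amide enolate) | COC[C@H]1CCCN1C([O-])=C1C=CCC=C1C.[K+] | intermediate
6 | [(1R)-1,2-dimethylcyclohexa-2,5-dien-1-yl][(2R)-2-(methoxymethyl)pyrrolidin-1-yl]methanone | COC[C@H]1CCCN1C(=O)[C@]1(C)C=CCC=C1C | intermediate
7 | [(1R)-1,2-dimethylcyclohexa-2,5-dien-1-yl]methanol | OC[C@]1(C)C=CCC=C1C | intermediate
8 | tert-butyl{[(1R)-1,2-dimethylcyclohexa-2,5-dien-1-yl]methoxy}diphenylsilane | CC(C)(C)[Si](c1ccccc1)(c1ccccc1)OC[C@]1(C)C=CCC=C1C | intermediate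
9 | (4R)-4-{[tert-butyl(diphenyl)silyl]oxymethyl}-3,4-dimethylcyclohexa-2,5-dien-1-one | CC(C)(C)[Si](c1ccccc1)(c1ccccc1)OC[C@]1(C)C=CC(=O)C=C1C | intermediate
10 | (1S,4R)-4-{[tert-butyl(diphenyl)silyl]oxymethyl}-3,4-dimethylcyclohexa-2,5-dien-1-ol (OH cis to CH2OSi) | CC(C)(C)[Si](c1ccccc1)(c1ccccc1)OC[C@]1(C)C=C[C@H](O)C=C1C | intermediate
11 | 3-methylbut-2-enoic acid | CC(C)=CC(=O)O | starting material
12 | (1R,4R)-4-{[tert-butyl(diphenyl)silyl]oxymethyl}-3,4-dimethylcyclohexa-2,5-dien-1-yl 3-methylbut-2-enoate (ester oxygen cis to the C4 methyl) | CC(C)(C)[Si](c1ccccc1)(c1ccccc1)OC[C@]1(C)C=C[C@@H](OC(=O)C=C(C)C)C=C1C | intermediate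
13 | trimethylsilyl ketene acetal of 12 (1-dienyloxy-3-methyl-1-trimethylsilyloxybuta-1,3-diene) | CC(C)(C)[Si](c1ccccc1)(c1ccccc1)OC[C@]1(C)C=C[C@@H](OC(O[Si](C)(C)C)=CC(C)=C)C=C1C | intermediate
14 | trimethylsilyl ester of acid 15 | CC(C)(C)[Si](c1ccccc1)(c1ccccc1)OC[C@]1(C)[C@@H](C(C(C)=C)C(=O)O[Si](C)(C)C)C=CC=C1C | intermediate
15 | 2-[6-({[tert-butyl(diphenyl)silyl]oxy}methyl)-5,6-dimethylcyclohexa-2,4-dien-1-yl]-3-methylbut-3-enoic acid (side chain cis to the ring C6 methyl; C9 epimers) | CC(C)(C)[Si](c1ccccc1)(c1ccccc1)OC[C@]1(C)[C@@H](C(C(C)=C)C(=O)O)C=CC=C1C | intermediate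
16 | 2-[6-(hydroxymethyl)-5,6-dimethylcyclohexa-2,4-dien-1-yl]-3-methylbut-3-enoic acid (C9 epimers) | OC[C@]1(C)[C@@H](C(C(C)=C)C(=O)O)C=CC=C1C | intermediate
17 | 8,8a-dimethyl-4-(prop-1-en-2-yl)-1,4,4a,8a-tetrahydro-3H-isochromen-3-one (trans-fused; C9 epimers) | C=C(C)C1C(=O)OC[C@@]2(C)C(C)=CC=C[C@H]12 | intermediate
18 | lithium enolate of lactone 17 | C=C(C)C1=C([O-])OC[C@@]2(C)C(C)=CC=C[C@H]12.[Li+] | intermediate
19 | 4,8,8a-trimethyl-4-(prop-1-en-2-yl)-1,4,4a,8a-tetrahydro-3H-isochromen-3-one (trans-fused; 4-methyl opposite to the 8a-methyl) | C=C(C)[C@]1(C)C(=O)OC[C@@]2(C)C(C)=CC=C[C@H]12 | intermediate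
20 | 4,8,8a-trimethyl-4-(prop-1-en-2-yl)-1,4,4a,5,6,8a-hexahydro-3H-isochromen-3-one | C=C(C)[C@]1(C)C(=O)OC[C@@]2(C)C(C)=CCC[C@H]12 | intermediate
21 | 4,8,8a-trimethyl-4-(prop-1-en-2-yl)-3,4,4a,5,6,8a-hexahydro-1H-isochromen-3-ol (lactol, both anomers) | C=C(C)[C@]1(C)C(O)OC[C@@]2(C)C(C)=CCC[C@H]12 | intermediate
22 | [6-(3,4-dimethylpent-4-en-1-yn-3-yl)-1,2-dimethylcyclohex-2-en-1-yl]methanol (CH2OH trans to the C6 substituent) | C=C(C)[C@](C)(C#C)[C@H]1CCC=C(C)[C@]1(C)CO | intermediate
23 | 6-(3,4-dimethylpent-4-en-1-yn-3-yl)-1,2-dimethylcyclohex-2-ene-1-carbaldehyde (ene precursor) | C=C(C)[C@](C)(C#C)[C@H]1CCC=C(C)[C@]1(C)C=O | intermediate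
24 | 4-ethynyl-4,8,8a-trimethyl-3-methylidene-1,2,3,4,4a,5,6,8a-octahydronaphthalen-1-ol (ene product; 6β axial OH, trans-decalin) | O[C@@H]1CC(=C)[C@](C)(C#C)[C@H]2CCC=C(C)[C@]12C | intermediate
25 | 4-ethynyl-4,8,8a-trimethyl-3-methylidene-3,4,4a,5,6,8a-hexahydronaphthalen-1(2H)-one | O=C1CC(=C)[C@](C)(C#C)[C@H]2CCC=C(C)[C@]12C | intermediate
26 | 4-ethynyl-3,4,8,8a-tetramethyl-4a,5,6,8a-tetrahydronaphthalen-1(4H)-one | O=C1C=C(C)[C@](C)(C#C)[C@H]2CCC=C(C)[C@]12C | intermediate
27 | 3β,4β-epoxide of enone 26 | O=C1C=C(C)[C@](C)(C#C)[C@H]2CC[C@@H]3O[C@]3(C)[C@]12C | intermediate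
28 | 3β,4β-epoxy-9-ethynyl-7-en-6α-ol | O[C@H]1C=C(C)[C@](C)(C#C)[C@H]2CC[C@@H]3O[C@]3(C)[C@]12C | intermediate
29 | 6α-acetate of 28 | CC(=O)O[C@H]1C=C(C)[C@](C)(C#C)[C@H]2CC[C@@H]3O[C@]3(C)[C@]12C | intermediate
30 | 6α-acetoxy-3β,4β-epoxy-9-ethynyl-7β,8β-diol | CC(=O)O[C@H]1[C@H](O)[C@](C)(O)[C@](C)(C#C)[C@H]2CC[C@@H]3O[C@]3(C)[C@]12C | intermediate
31 | 6α-acetoxy-9-ethynyl-3-ene-7β,8β-diol | CC(=O)O[C@H]1[C@H](O)[C@](C)(O)[C@](C)(C#C)[C@H]2CCC=C(C)[C@]12C | intermediate
32 | 6α-acetoxy-9-[(E)-2-(tributylstannyl)ethenyl]-3-ene-7β,8β-diol | CC(=O)O[C@H]1[C@H](O)[C@](C)(O)[C@](C)(/C=C/[Sn](CCCC)(CCCC)CCCC)[C@H]2CCC=C(C)[C@]12C | intermediate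
33 | 4-bromofuran-2(5H)-one | BrC1=CC(=O)OC1 | starting material
34 | CNP0279118.1 | CC(=O)O[C@H]1[C@H](O)[C@](C)(O)[C@](C)(/C=C/C2=CC(=O)OC2)[C@H]2CCC=C(C)[C@]12C | target

**Totals**

Total step count: 22. Longest linear sequence: 22 steps (from 2-methylbenzoic acid; all other inputs are purchased).

**Steps most likely to fail**

Step 7. The activated bis-allylic alcohol may ionise, so that the carboxylate attacks without clean inversion or at an allylic terminus. In the fallback the oxygen is placed directly on the methyl face instead of by inversion. Diene 8 would be deprotonated at the doubly allylic C2 methylene (s-BuLi, Me2NCH2CH2NMe2, THF, −78 °C) to the pentadienyllithium F1. This anion would be hydroxylated at its central carbon with 2-(phenylsulfonyl)-3-phenyloxaziridine, which should approach anti to the silyloxymethyl group, giving the trans-dienol F2. Carbodiimide esterification with 11 (dicyclohexylcarbodiimide, DMAP) then gives 12 with retention, where the route is rejoined.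

Step 10. The alkylation of the lactone enolate may show poor facial selectivity, or methylation may occur at the far end of the dienolate. In the fallback the C20 methyl is carried in the acid, so that the quaternary C9 is created in the sigmatropic step. Dienol 10 would be esterified under the Mitsunobu conditions of step 7 with 2,3-dimethylbut-2-enoic acid to the ester F3. γ-Deprotonation and silylation give the ketene acetal F4, which rearranges to the silyl ester F5 and, after hydrolysis, to the acid F6. Desilylation to the hydroxy acid F7 and lactonisation as in step 9 give 19 together with its C9 epimer F8, which would be separated by chromatography. The route continues from 19.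

Step 12. Ring-opening of the hindered lactol may be so slow that the diazophosphonate anion decomposes before it condenses with the aldehyde form. The fallback uses a more nucleophilic phosphorus ylide and a separate elimination. Lactone 20 would be reduced with i-Bu2AlH and the lactol 21 isolated. Wittig chloromethylenation with the ylide from (chloromethyl)triphenylphosphonium chloride and KN(SiMe3)2 gives the chloroalkene F9 as an E/Z mixture. Dehydrochlorination with excess LiN(i-Pr)2 gives the alkynol 22, where the route is rejoined.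

**Further compounds**

F1 | step 7 | pentadienyllithium from 8 (lithium 4-{[tert-butyl(diphenyl)silyl]oxymethyl}-3,4-dimethylcyclohexa-2,5-dien-1-ide) | CC(C)(C)[Si](c1ccccc1)(c1ccccc1)OC[C@]1(C)C=C[CH-]C=C1C.[Li+]
F2 | step 7 | (1R,4R)-4-{[tert-butyl(diphenyl)silyl]oxymethyl}-3,4-dimethylcyclohexa-2,5-dien-1-ol (OH trans to CH2OSi) | CC(C)(C)[Si](c1ccccc1)(c1ccccc1)OC[C@]1(C)C=C[C@@H](O)C=C1C
F3 | step 10 | (1R,4R)-4-{[tert-butyl(diphenyl)silyl]oxymethyl}-3,4-dimethylcyclohexa-2,5-dien-1-yl 2,3-dimethylbut-2-enoate | CC(C)(C)[Si](c1ccccc1)(c1ccccc1)OC[C@]1(C)C=C[C@@H](OC(=O)C(C)=C(C)C)C=C1C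
F4 | step 10 | trimethylsilyl ketene acetal of F3 | CC(C)(C)[Si](c1ccccc1)(c1ccccc1)OC[C@]1(C)C=C[C@@H](OC(O[Si](C)(C)C)=C(C)C(C)=C)C=C1C
F5 | step 10 | trimethylsilyl ester of F6 | CC(C)(C)[Si](c1ccccc1)(c1ccccc1)OC[C@]1(C)[C@@H](C(C)(C(C)=C)C(=O)O[Si](C)(C)C)C=CC=C1C
F6 | step 10 | 2-[6-({[tert-butyl(diphenyl)silyl]oxy}methyl)-5,6-dimethylcyclohexa-2,4-dien-1-yl]-2,3-dimethylbut-3-enoic acid (C9 epimers) | CC(C)(C)[Si](c1ccccc1)(c1ccccc1)OC[C@]1(C)[C@@H](C(C)(C(C)=C)C(=O)O)C=CC=C1C
F7 | step 10 | 2-[6-(hydroxymethyl)-5,6-dimethylcyclohexa-2,4-dien-1-yl]-2,3-dimethylbut-3-enoic acid (C9 epimers) | OC[C@]1(C)[C@@H](C(C)(C(C)=C)C(=O)O)C=CC=C1C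
F8 | step 10 | C9 epimer of lactone 19 | C=C(C)[C@@]1(C)C(=O)OC[C@@]2(C)C(C)=CC=C[C@H]12
F9 | step 12 | [6-(1-chloro-3,4-dimethylpenta-1,4-dien-3-yl)-1,2-dimethylcyclohex-2-en-1-yl]methanol (E/Z mixture) | C=C(C)[C@](C)(C=CCl)[C@H]1CCC=C(C)[C@]1(C)CO
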